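Turn every percentage back into molarity before reading the runs.

| flask | solid substrate | remark | time |
|---|---|---|---|
| Thursday's | 0.15 M | run made earlier |  |
| Saturday's | 0.23 M | run made earlier |  |
| flask | 0.31 M |  | 25 min |

| run | time / min | target / % | starting material / % |
|---|---|---|---|
| Thursday's | 1.33 | 1.9 | 4.3 |
| Thursday's | 4.00 | 4.4 | 6.7 |
| Thursday's | 8.00 | 7.7 | 9.2 |
| Thursday's | 10.0 | 8.4 | 9.4 |
| Thursday's | 15.0 | 9.9 | 10.5 |
| Saturday's | 1.33 | 0.6 | 1.8 |
| Saturday's | 4.00 | 3.8 | 4.2 |
| Saturday's | 8.00 | 5.9 | 5.0 |
| Saturday's | 10.0 | 6.4 | 5.1 |
| Saturday's | 15.0 | 6.5 | 7.1 |

(each reading ± 0.5 percentage points)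

- solid substrate is a solid; its amount is given per volume of the solution
- steps thought possible: starting material <-> target; starting material <-> isomer of the product A; starting material <-> third isomer; solid substrate <-> starting material; target <-> isomer of the product B
- at the start none of the solid substrate is in solution
- starting material means what is dissolved; the solid is not counted in it

* how much target there is at 25 min, in percent of the solid substrate charged
* concentration of starting material in solution at 25 min, in percent of saturation

At the last reading, 15.0 min, Thursday's target stood at 0.0149 M and Saturday's at 0.0150 M, so at that reading the level did not follow the charge: zero order in the solid charged, as far as this pair of readings goes. I took their mean, c, and divided it by the charge c₀ of this flask. The result, N, is the share of the charge that this common target level amounts to.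

c = 0.0149 M

N = c / c₀ = 4.81%

Was one number enough? Across charges, roughly: at 10.0 min the two runs stood at 0.0126 M and 0.0147 M, and each reading scatters by 0.5 percentage points of its own charge. Across time, I doubted it. From 10.0 min on, Thursday's target rose from 8.4% to 9.9%, Saturday's from 6.4% to 6.5%, so I expected somewhat more than N at 25 min. These readings did not part a saturated solution from a balance of dissolving against onward loss, so I committed to no saturation figure.

The forecast, holding that “excess solid dissolves towards a fixed saturation”, gave 5.3% of target (4.7% to 6.1%) and starting material at 80% of saturation (65% to 93%).

The flask gave 5.44%, which is 1.13 times N, with starting material at 17.9% of saturation. Solid substrate stood at 41.4% of the charge, and starting material was made 1.01 times as fast as it was used up, each step taken net.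

    starting material ⇌ target (K = 0.980, k = 1.10 min⁻¹)
    starting material ⇌ isomer of the product A (K = 250, k = 0.390 min⁻¹)
    starting material ⇌ third isomer (K = 0.430, k = 0.880 min⁻¹)
    solid substrate ⇌ starting material, rate k4*(cs4 - [starting material]) while solid is left; crystals form when [starting material] > cs4 (solubility = 0.0970 M, k = 0.0870 min⁻¹)
    target ⇌ isomer of the product B (K = 0.600, k = 0.200 min⁻¹)

For the neighbour charged with 0.12 M, c gives 12.4%. Computed, it holds 4.87% at 25.0 min, its solid substrate at 0%.

The numbers in the tables were computed for an exercise.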